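A ratio ran this flask in my head: the substrate standing in it over what the feed brings per minute. That ratio is τ, the substrate's lifetime (its pseudo-first-order lifetime), and the dosing time over τ counts the turnovers, N.

- Thursday's: substrate 25 mM (fed, over 2.0 h); acid 0.025 mM; the very flask that is asked about, followed so far
- flask: substrate 25 mM (fed, over 2.0 h); acid 0.0250 mM; time 2.0 h

Thursday's run (percent of the substrate charged)

| time / min | substrate / % | target / % |
|---|---|---|
| 6.00 | 4.4 | 0.4 |
| 12.0 | 6.9 | 2.8 |
| 20.0 | 5.0 | 11.5 |
| 25.0 | 3.9 | 17.5 |
| 30.0 | 2.8 | 21.3 |
| 40.0 | 2.7 | 31.0 |

(readings scatter by 0.5 percentage points)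

- acid is the free proton; pH is minus the decimal logarithm of its molar concentration
- the numbers in the tables scatter with a standard deviation of 0.5 percentage points
- percentages count the whole charge, also what has not yet gone in

1. part of the substrate that has reacted at 2.0 h
2. pH of the solution at 2.0 h

At the peak reading, 6.9% at 12.0 min, I took substrate as neither rising nor falling, so consumption about equalled the feed and τ read 8.28 min. By 40.0 min the reading was nearly flat at 2.7%, and τ, the standing share times the dosing time, had come down to 3.24 min, so N was 37.0.

I took the settings in turn. By hand, I expected less starting acid to slow the first minutes; but in this flask the τ I read shortened as target grew, so I took the reaction to feed itself and the charge to count early. With τ held fixed and substrate flat, the share standing when the feed ends is 1/N, so a longer feed leaves less. After the feed, each τ cuts the rest by a factor e, but the asked time falls at the feed's end. So I reckoned about 97.3% reacted, and somewhat more if τ went on shortening; I made no pH of my own.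

The forecast stood higher, at 98.6% and pH 3.42, on the ground that “the reaction speeds up as target forms”.

The flask gave 98.8% and pH 2.76, so the forecast's pH lay above it.

    substrate + acid → weak acid + acid + target (k = 6.83 M⁻¹ s⁻¹)
    weak acid ⇌ conjugate base + acid, settled at all times (K = 1.30 × 10⁻⁴ M)
    substrate → weak acid + target (k = 7.82 × 10⁻⁵ s⁻¹)
    substrate + target → side product (k = 0.00654 M⁻¹ s⁻¹)

At 2.0 h the half-life of substrate by the step with acid was 0.98 min, a lifetime by that step of 1.41 min, shorter than the 3.24 min I had read at 40.0 min. That lifetime is 1.17% of the dosing time, and at 2.0 h the flask still held 1.2% of substrate, so the flask had not come to rest. The same flask read at 3.0 h, about 42.6 such lifetimes after the feed ended, held 0% of substrate. Left until 20.0 h, the flask gained 1.2 percentage points more reacted, reaching 100%, with target at 98.2%.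

The numbers in the tables were computed for substances that don't exist, noise included.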